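**Retrosynthetic overview**
- Phyltetralin (C24H32O6) is an isomer of the dimer of (E)-3,4-dimethoxycinnamyl methyl ether (2 × C12H16O3). C2 and C3 of ring B with their CH2OMe arms are the β-carbons of two identical C6C3 units, C1 and C4 are their benzylic α-carbons, and C8a is the veratryl carbon para to a methoxy group.
- Key disconnection: C2–C3 (union of two like-polarity β-carbons) and C1–C8a, both made in one enantioselective radical-cation cyclodimerisation (formal [4+2], the second styrene acting as vinylarene diene). It closes ring B onto the bought ring A and sets C1, C2 and C3 as a group, with no redox change and no protecting group.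
- The monomer comes in two steps from methyl (E)-3,4-dimethoxycinnamate (1,2-reduction, O-methylation). Rings A and C are bought; ring B is the only ring formed.

Key step: step 3

Remark: the sense of induction of a chiral counteranion cannot be predicted from first principles; the antipode of the IDPi anion that leads to the (1R,2S,3S) series is to be fixed in the first experiment, both antipodes being accessible from (R)- or (S)-BINOL.

**Step 1**
Reactants: 1 methyl (E)-3-(3,4-dimethoxyphenyl)prop-2-enoate
Product: 3 (E)-3-(3,4-dimethoxyphenyl)prop-2-en-1-ol, via (E)-3-(3,4-dimethoxyphenyl)prop-2-enal 2 (not isolated)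
Conditions: iBu2AlH (2.5 equiv), CH2Cl2, −78 to 0 °C; aq. potassium sodium tartrate work-up
Reagents that add atoms: none
Why: Aluminium hydride 1,2-reduction of an α,β-unsaturated ester, which should pass through aldehyde 2 to the allylic alcohol at low temperature without touching the conjugated (E)-alkene; no stereocentre is formed.

**Step 2**
Reactants: 3 (E)-3-(3,4-dimethoxyphenyl)prop-2-en-1-ol
Product: 5 (E)-1,2-dimethoxy-4-(3-methoxyprop-1-en-1-yl)benzene, via sodium (E)-3-(3,4-dimethoxyphenyl)prop-2-en-1-olate 4 (not isolated)
Conditions: NaH (1.3 equiv), MeI (1.5 equiv), THF, 0 °C to rt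
Reagents that add atoms: iodomethane, CI
Why: Williamson ether synthesis, in which alkoxide 4 is methylated at oxygen by SN2 attack on iodomethane while the (E)-alkene and the aryl ethers are inert to NaH.

**Step 3**
Reactants: 5 (E)-1,2-dimethoxy-4-(3-methoxyprop-1-en-1-yl)benzene (two molecules)
Product: 7 phyltetralin [(1R,2S,3S)-1-(3,4-dimethoxyphenyl)-6,7-dimethoxy-2,3-bis(methoxymethyl)-1,2,3,4-tetrahydronaphthalene], via 8a-H isotoluene cycloadduct 6 (not isolated)
Conditions: [2,4,6-tris(4-methoxyphenyl)pyrylium][IDPi] (2 mol%; IDPi = confined BINOL-derived N-triflyl imidodiphosphorimidate anion, antipode as fixed in the remark), CH2Cl2 (0.2 M), 450 nm LEDs, −78 °C, Ar; then warm to rt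
Reagents that add atoms: none
Why: Proposed new method: electron transfer from 5 to the excited pyrylium should give the styrene radical cation as an ion pair with the chiral anion; it adds head-to-head through its β-carbon to the β-carbon of a second molecule of 5 (C2–C3 bond) to give a 1,4-distonic radical cation, whose benzylic cation end attacks the other veratryl ring para to its 3-methoxy group (C1–C8a bond), and back electron transfer from the pyranyl radical followed by acid-mediated 1,3-prototropy of isotoluene 6 restores ring A, so that the whole event is a redox-neutral, isomerising formal [4+2] with the second styrene as vinylarene diene. The closest known reaction types are the radical-cation cyclodimerisation of styrenes and 1,1-diarylethylenes to 1-aryltetralins under photoinduced electron transfer, and the counteranion-directed enantioselective radical-cation [2+2] and Diels–Alder cycloadditions of anethole-type (E)-β-alkylstyrenes, which share the enantio-determining β–β bond formation proposed here. Ring B is closed stepwise, C2–C3 intermolecularly and then C1–C8a by 6-endo Friedel–Crafts-type attack of the cation on the arene; four-membered-ring closure of the same 1,4-intermediate is expected to be reversible under the oxidising conditions in this electron-rich series, whereas arene attack becomes irreversible on rearomatisation. C2 and C3 are set together in the β–β bond formation: their trans relation follows from the anti approach of two (E)-alkenes, as in the all-trans cyclobutanes of this reaction class, and their absolute sense is imposed by the confined chiral anion paired with the radical cation; C1 is relayed by substrate control through a chair-like closure that places the aryl group equatorial and trans to the C2 arm, which is also the most stable all-equatorial isomer, and the C8a centre of 6 is erased on aromatisation. The step needs head-to-head regiochemistry (secured by formation of two benzylic centres), attack at C6 and not C2 of the veratryl ring (para-methoxy activation, less hindrance) and enantiofacial discrimination (low temperature, no achiral counterion present). Two molecules of 5 give one molecule of 7 and no co-product.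

**Compound list**
1 | methyl (E)-3-(3,4-dimethoxyphenyl)prop-2-enoate | COC(=O)/C=C/c1ccc(OC)c(OC)c1 | starting material
2 | (E)-3-(3,4-dimethoxyphenyl)prop-2-enal | O=C/C=C/c1ccc(OC)c(OC)c1 | intermediate (not isolated)
3 | (E)-3-(3,4-dimethoxyphenyl)prop-2-en-1-ol | OC/C=C/c1ccc(OC)c(OC)c1 | intermediate
4 | sodium (E)-3-(3,4-dimethoxyphenyl)prop-2-en-1-olate | [Na+].[O-]C/C=C/c1ccc(OC)c(OC)c1 | intermediate (not isolated)
5 | (E)-1,2-dimethoxy-4-(3-methoxyprop-1-en-1-yl)benzene | COC/C=C/c1ccc(OC)c(OC)c1 | intermediate
6 | (1R,2S,3S)-1-(3,4-dimethoxyphenyl)-6,7-dimethoxy-2,3-bis(methoxymethyl)-1,2,3,8a-tetrahydronaphthalene (8a-H isotoluene cycloadduct, C8a configuration not defined) | COC[C@H]1C=C2C=C(OC)C(OC)=CC2[C@@H](c2ccc(OC)c(OC)c2)[C@@H]1COC | intermediate (not isolated)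
7 | phyltetralin, (1R,2S,3S)-1-(3,4-dimethoxyphenyl)-6,7-dimethoxy-2,3-bis(methoxymethyl)-1,2,3,4-tetrahydronaphthalene (all-trans) | COC[C@H]1Cc2cc(OC)c(OC)cc2[C@@H](c2ccc(OC)c(OC)c2)[C@@H]1COC | target

Total steps: 3. Longest linear sequence: 3 steps.

**Steps most likely to fail**

First, step 3 (Proposed new method). What may go wrong:
- weak enantiofacial discrimination by the counteranion in the β–β bond formation;
- collapse of the 1,4-radical cation to the four-membered ring, or chain growth to oligomers, instead of attack on the arene;
- over-oxidation of the product at the doubly benzylic C1–H.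

The fallback uses known reaction types; it sets out from 1 and comes back to the route at 7. Hydrogenation of 1 (H2, Pd/C, EtOAc) should give methyl 3-(3,4-dimethoxyphenyl)propanoate F1, and saponification (LiOH, THF/H2O) 3-(3,4-dimethoxyphenyl)propanoic acid F2. Activation with pivaloyl chloride/Et3N gives 3-(3,4-dimethoxyphenyl)propanoic pivalic anhydride F3, which acylates (R)-4-benzyloxazolidin-2-one (LiCl, THF) to (R)-4-benzyl-3-[3-(3,4-dimethoxyphenyl)propanoyl]oxazolidin-2-one F4. Oxidative homocoupling of the lithium enolate of F4 (LiN(iPr)2, THF, −78 °C, then PhI(OAc)2) is an auxiliary-controlled union of two α-carbons in which each enolate reacts on the face away from the benzyl group; it should give the (2S,3S)-bis-imide (4R,4'R)-3,3'-[(2S,3S)-2,3-bis(3,4-dimethoxybenzyl)butanedioyl]bis(4-benzyloxazolidin-2-one) F5. LiBH4 (THF/MeOH, 0 °C) should release the auxiliary and give (2S,3S)-2,3-bis(3,4-dimethoxybenzyl)butane-1,4-diol F6, and NaH/MeI (THF) the bis(methyl ether) (2S,3S)-1,4-bis(3,4-dimethoxyphenyl)-2,3-bis(methoxymethyl)butane F7. DDQ (1 equiv, CH2Cl2, no strong acid, so that benzylic hydride abstraction rather than aryl–aryl coupling operates) should then abstract hydride from one of the two homotopic benzylic CH2 groups. The p-methoxybenzyl cation should close ring B on the other veratryl ring, trans to the C2 arm, to give 7.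

Second, step 2. What may go wrong: ionisation of the electron-rich cinnamyl C–O bond during work-up or chromatography (allyl cation formation, oligomerisation), and carry-over of iodide or base traces that would quench the photocatalyst of step 3. The fallback sets out from 3 and comes back at 5. It forms the other C–O bond: catalytic TsOH in MeOH at rt ionises 3 to the 1-arylallyl cation, which methanol traps, and under the reversible conditions the conjugated linear (E)-ether 5 should accumulate as the thermodynamic product. The oxygen of 5 then comes from methanol and no alkyl halide or metal base is used.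

Third, step 1. What may go wrong: competing 1,4-hydride delivery giving the saturated alcohol, stalling at aldehyde 2 on under-dosing, and retention of product in aluminium gels. The fallback sets out from 1 and comes back at 3. Saponification (LiOH, THF/H2O) gives (E)-3-(3,4-dimethoxyphenyl)prop-2-enoic acid F8. Activation with ethyl chloroformate/Et3N (THF, 0 °C) gives ethyl carbonic (E)-3-(3,4-dimethoxyphenyl)prop-2-enoic anhydride F9, which NaBH4 (THF/H2O, 0 °C) should reduce chemoselectively at the acyl carbon to 3.

**Further compounds**
F1 | step 3 | methyl 3-(3,4-dimethoxyphenyl)propanoate | COC(=O)CCc1ccc(OC)c(OC)c1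
F2 | step 3 | 3-(3,4-dimethoxyphenyl)propanoic acid | OC(=O)CCc1ccc(OC)c(OC)c1
F3 | step 3 | 3-(3,4-dimethoxyphenyl)propanoic pivalic anhydride | CC(C)(C)C(=O)OC(=O)CCc1ccc(OC)c(OC)c1
F4 | step 3 | (R)-4-benzyl-3-[3-(3,4-dimethoxyphenyl)propanoyl]oxazolidin-2-one | O=C(CCc1ccc(OC)c(OC)c1)N1[C@H](Cc2ccccc2)COC1=O
F5 | step 3 | (4R,4'R)-3,3'-[(2S,3S)-2,3-bis(3,4-dimethoxybenzyl)butanedioyl]bis(4-benzyloxazolidin-2-one) | O=C(N1[C@H](Cc2ccccc2)COC1=O)[C@@H](Cc1ccc(OC)c(OC)c1)[C@H](Cc1ccc(OC)c(OC)c1)C(=O)N1[C@H](Cc2ccccc2)COC1=O
F6 | step 3 | (2S,3S)-2,3-bis(3,4-dimethoxybenzyl)butane-1,4-diol | OC[C@@H](Cc1ccc(OC)c(OC)c1)[C@H](Cc1ccc(OC)c(OC)c1)CO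
F7 | step 3 | (2S,3S)-1,4-bis(3,4-dimethoxyphenyl)-2,3-bis(methoxymethyl)butane | COC[C@@H](Cc1ccc(OC)c(OC)c1)[C@H](Cc1ccc(OC)c(OC)c1)COC
F0 | step 2 | none | none
F8 | step 1 | (E)-3-(3,4-dimethoxyphenyl)prop-2-enoic acid | OC(=O)/C=C/c1ccc(OC)c(OC)c1
F9 | step 1 | ethyl carbonic (E)-3-(3,4-dimethoxyphenyl)prop-2-enoic anhydride | CCOC(=O)OC(=O)/C=C/c1ccc(OC)c(OC)c1
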